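# Proposed total synthesis of CNP0159184.1 by ozonolytic opening of an epoxy-octalin

## Analysis of the target

The target (31) is a germacranolide. Its ten-membered carbocycle C1–C10 carries a butenolide fused at C6–C7 (O6–C12(=O)–C11=C7), with C13 as an acetoxymethyl group on C11. Six stereocentres lie on the carbocycle: C1 (S, free secondary alcohol), C4 (R) and C5 (S) (a cis-fused trisubstituted epoxide, methyl on C4), C6 (S, lactone carbinol), C8 (S, tiglate) and C10 (R, secondary methyl). Drawn as a flat ring, the oxygens on C1, C6 and C8, the epoxide oxygen and the C10 methyl all point to the same face. The C4–C8 segment is contiguous, but C1/C10 are insulated from it by methylene groups (C2, C3 and C9), so 1,2-induction alone cannot relate all the centres. The sensitive groups are the epoxide (acid; transannular attack by the C1 hydroxyl), the allylic acetate and tiglate (base, nucleophiles), and the butenolide, which can migrate from O6 to O8 once O8 is free. The hard part is the medium ring: direct closure of a ten-membered ring is costly, and stereocontrol on the flexible ring is unreliable. The strategy rests on one feature. C1 and C6 sit opposite each other in the ring and both carry oxygen, so the ring is the formal cleavage product of a C1=C6 ring-fusion alkene of an octalin whose ring A is C1–C6 and whose ring B is C6–C10 plus C1.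

## Retrosynthetic reasoning

**31 ⇐ 30 ⇐ 28 + 29.** The last bonds made are the C8–O acyl bond and, by desilylation, the free C1–OH. They come last because the tiglate would not survive ozonolysis or enolate chemistry and a free C1 hydroxyl can attack the epoxide across the ring. The two hydroxyls must be told apart, so O8 carries a triethylsilyl group (15 to 27) and O1 a tert-butyldimethylsilyl group (20 to 30). Two silyl ethers of equal stability could not be opened in sequence; with this pair O8 is freed first (28), acylated with 29, and O1 is released at the end.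

**28 ⇐ 27 ⇐ 26 ⇐ 24 ⇐ 22 ⇐ 20.** The butenolide is traced to the saturated γ-lactone 20. The O13 acetyl group is removed, the C7=C11 bond goes back to a selenoxide syn-elimination in 24, and the C11–Se and C11–C13 bonds to two successive enolate reactions. The order matters: each electrophile enters on the face of H7, so C13 goes on first (22) and selenium second (24). Only selenium cis to H7 can eliminate into the ring instead of toward the carbinol carbon C13.

**20 ⇐ 19 ⇐ 17.** Cutting the lactone C12–O6 bond and the C1–H and C6–H bonds leads to the 1,6-diketone ester 17. Both carbonyls are reduced together and at once, because 17 is prone to transannular aldol reaction. The C6 alkoxide then closes onto the C12 ester; O8 cannot compete because it is silylated. The reduction must set C1 and C6, and its handles are the C10 methyl next to C1 and the epoxide oxygen next to C6.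

**17 ⇐ 15 (key disconnection).** C1 and C6 are rejoined by a double bond, which folds the ten-membered ring into rings A and B of octalin 15. The cut is made here because it is the only one that produces the medium ring without a cyclisation. It also places C4, C5, C8 and C10 on six-membered rings, where they can be set reliably. The forward reaction has only to cleave one electron-rich alkene in the presence of an allylic epoxide.

**15 ⇐ 14 ⇐ 13.** The O8–Si bond and the C8–H bond are cut, giving the β,γ-unsaturated ketone 13. The reduction must place O8 cis to the C10 methyl, and silylation must follow before O8 can lactonise onto C12.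

**13 ⇐ 10 + 11.** The C7–C11 bond is cut. Alkylation of the extended enolate of enone 10 at C7 attaches the acetate arm (C11, C12) and moves the double bond from C6=C7 to the ring fusion C1=C6 in one operation. Deprotonation can extend the enolate only through C1, because the other γ-position, C5, is an epoxide carbon. The configuration at C7 is of no consequence for 31, where C7 is trigonal.

**10 ⇐ 9.** The epoxide C–O bonds are cut. In dienone 9 the C4=C5 bond is the distal, electron-rich alkene, so an electrophilic oxidant finds it. One point needs care: nothing in ring B reaches C4/C5, so the epoxide face cannot follow from C10. It is therefore set by the catalyst in a Shi epoxidation.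

**9 ⇐ 7.** The C6=C7 bond is cut by a retro-aldol condensation. Ring B closes when the methyl ketone of 7 condenses with the ring carbonyl.

**7 ⇐ 5 ⇐ 4 ⇐ 3.** The 3-methylcyclohexenone ring A is an aryl methyl ether in disguise. Birch reduction of 4 and hydrolysis of 5 give 7 with the ring oxygen at C6 and the methyl on C4. The side-chain ketone is masked as the dioxolane during the dissolving-metal step.

**3 ⇐ 1 + 2.** The C1–C10 bond is cut. A rhodium-catalysed asymmetric conjugate addition of 1 to 2 forms it and sets C10, the only stereocentre carried into step 6.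

## Alternatives that were turned down

**Alternative 1:** The C5–C6 bond and the lactone C12–O6 bond are cut, leading to the open-chain Z-alkenyl iodide aldehyde A2. In the forward direction a Nozaki–Hiyama–Kishi reaction (divalent chromium, catalytic nickel) would convert the C5–iodine bond into an alkenylchromium that adds to the C6 aldehyde. The C6 alkoxide would then close onto the cis C12 ester to give the deoxy lactone A1, whose 4,5-alkene is epoxidised last.
- For: carbocycle and butenolide form in one step, the route is convergent, and the tiglate and acetate are already in place, so far fewer functional-group steps follow ring formation than in the chosen route. On this point the alternative is stronger.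
- Against: the closure is a ten-membered ring formation from a chain, with the usual entropic cost, high dilution and large excess of metal. C6 is created during the closure with no nearby controlling element. A2 holds three stereocentres, a tetrasubstituted enoate aldehyde and a Z-trisubstituted iodide, and needs a long synthesis of its own. The final epoxidation must pick one face of a medium-ring alkene.
- Comparison: the chosen strategy gives up convergence and late-stage economy, but obtains the ring by cleavage, not closure, and sets four of the six centres on cyclohexenes.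

**Alternative 2:** The C10–C1 and C4–C5 bonds are cut. Enone A4 and cyclobutene A5 would combine in a [2+2] photocycloaddition to the photoadduct A3, and thermal cleavage of its bicyclo[2.2.0]hexane unit would then release a cyclodeca-1,5-diene.
- For: two C–C bonds and the whole C1–C10 ring arise in two steps from very simple pieces, with C8 already in A4. No other plan reaches the ring skeleton as quickly.
- Against: the cycloaddition must choose the correct orientation of the unsymmetrical A5 and the correct face relative to the C8 silyloxy group. The diene formed afterwards has C1=C10 and C4=C5, so C1–OH and C10–H must be installed by a regio- and stereoselective hydration on a flexible ring. The whole C11–C13 unit and the C6 carbinol are still missing. Cyclodeca-1,5-dienes also undergo Cope rearrangement at the temperatures of the opening.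
- Comparison: the chosen route is longer up to the ring, but releases it with oxygen already on C1 and C6, C10 and C8 already set, and C11/C12 attached.

**Alternative 3:** The C6–O and C13–O bonds are cut, leading to the ring dienoic acid A7. A palladium-catalysed oxidative 1,4-acetoxylactonisation (divalent palladium, a quinone as terminal oxidant, acetate as external nucleophile) would add the carboxylate to C6 and acetate to C13, giving butenolide A6.
- For: one step creates the butenolide, the C6–O bond and the C13 acetate. This is clearly better than the four-step selenium sequence of the chosen route (steps 13–16).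
- Against: it is an end-game only. The ten-membered ring of A7, with its diene and four stereocentres, still has to be made, so the central problem is unsolved. The C6 configuration depends on the ring conformation during palladium attack. The acetonide standing in for the epoxide must later be converted from a trans-diol into an epoxide, which costs several steps. The PMB ether adds another deprotection.
- Comparison: the chosen strategy solves the ring problem first and accepts a longer butenolide end-game.

Key step: step 10

**Remarks on the chemistry**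
- Locants C1–C13 are those of the target ring and are used for every intermediate. "Δ1(6)-octalin" means the octahydronaphthalene with the double bond between the ring-fusion carbons C1 and C6.
- Compounds 6–10 are mixtures of epimers at C1 (and 8 at C6). These centres are erased in step 7, and the SMILES leave them open.
- The sense of induction in the catalyst-controlled steps 1, 6 and 8 is assigned from the usual facial models. If any is found to be opposite, the mirror-image ligand, ketone or oxazaborolidine is used.

## Route

Step 1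
Reactants: 1 (2-methoxy-4-methylphenyl)boronic acid; 2 (E)-pent-3-en-2-one
Product: 3 (4R)-4-(2-methoxy-4-methylphenyl)pentan-2-one
Conditions: [Rh(OH)((S)-BINAP)]2 (cat.), dioxane/H2O 10:1, 35 °C
Reagents that add atoms: none
Why: Hayashi–Miyaura asymmetric 1,4-addition: transmetalation gives an arylrhodium that inserts the (E)-enone, and water protonates the rhodium enolate. The BINAP ligand differentiates the enone faces and sets C10; (S)-BINAP is expected to give 4R for this (E)-alkyl enone.

Step 2
Reactants: 3 (4R)-4-(2-methoxy-4-methylphenyl)pentan-2-one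
Product: 4 2-[(2R)-2-(2-methoxy-4-methylphenyl)propyl]-2-methyl-1,3-dioxolane
Conditions: HOCH2CH2OH, p-TsOH·H2O (cat.), benzene, reflux, Dean–Stark
Reagents that add atoms: ethylene glycol, OCCO
Why: Acid-catalysed ketalisation driven by azeotropic removal of water. The dioxolane shields the side-chain ketone from the dissolving metal in step 3.

Step 3
Reactants: 4 2-[(2R)-2-(2-methoxy-4-methylphenyl)propyl]-2-methyl-1,3-dioxolane
Product: 5 2-[(2R)-2-(2-methoxy-4-methylcyclohexa-1,4-dien-1-yl)propyl]-2-methyl-1,3-dioxolane
Conditions: Li, NH3(l), THF, t-BuOH, −78 to −33 °C; then NH4Cl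
Reagents that add atoms: none
Why: Birch reduction of an alkyl-substituted aryl methyl ether: protonation occurs at the two unsubstituted positions ortho and meta to the methoxy group (C5 and C2), leaving the enol ether C6=C1 and the C3=C4 alkene. The benzylic centre C10 is not involved.

Step 4
Reactants: 5 2-[(2R)-2-(2-methoxy-4-methylcyclohexa-1,4-dien-1-yl)propyl]-2-methyl-1,3-dioxolane
Product: 7 3-methyl-6-[(2R)-4-oxopentan-2-yl]cyclohex-2-en-1-one (C1 epimers), via non-conjugated cyclohex-3-enone diketone 6 (not isolated)
Conditions: 1 M HCl, THF, 25 °C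
Reagents that add atoms: water, O
Why: Acid hydrolysis of the enol ether and the dioxolane, followed by acid-catalysed migration of the ring double bond into conjugation, the way 2-alkyl-5-methylanisoles give piperitone-type enones. C1 forms as an epimeric mixture, which does not matter.

Step 5
Reactants: 7 3-methyl-6-[(2R)-4-oxopentan-2-yl]cyclohex-2-en-1-one
Product: 9 (4R)-4,7-dimethyl-4,4a,5,6-tetrahydronaphthalen-2(3H)-one, via bicyclic ketol 8 (not isolated)
Conditions: KOH, MeOH, 60 °C
Reagents that add atoms: none
Why: Intramolecular aldol condensation, the ring-closing half of a Robinson annulation: the methyl-ketone enolate (C7) adds to the ring carbonyl C6 in a six-membered closure, and E1cB dehydration gives the linearly conjugated dienone, the only irreversible outlet. C10 is untouched.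

Step 6
Reactants: 9 (4R)-4,7-dimethyl-4,4a,5,6-tetrahydronaphthalen-2(3H)-one
Product: 10 (4R,7R,8S)-7,8-epoxy-4,7-dimethyl-4,4a,5,6,7,8-hexahydronaphthalen-2(3H)-one
Conditions: L-fructose-derived ketone of the Shi epoxidation (1,2:4,5-di-O-isopropylidene-β-L-erythro-2,3-hexodiulo-2,6-pyranose, 0.3 equiv), KHSO5 (as Oxone), K2CO3, Bu4NHSO4, MeCN/CH2(OMe)2/aq. Na2B4O7 buffer pH 10.5, 0 °C
Reagents that add atoms: potassium peroxymonosulfate, [K+].[O-]S(=O)(=O)OO
Why: Shi epoxidation: the chiral dioxirane is electrophilic and attacks the distal, more electron-rich C4=C5 bond in preference to the enone bond. The spiro transition state for a trisubstituted alkene fixes the face, and the L-fructose-derived catalyst is expected to give the 4R,5S epoxide (target locants) regardless of the remote C10 centre.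

Step 7
Reactants: 10 (4R,7R,8S)-7,8-epoxy-4,7-dimethyl-4,4a,5,6,7,8-hexahydronaphthalen-2(3H)-one; 11 methyl bromoacetate
Product: 13 methyl 2-[(4R,5S,7S,10R)-4,5-epoxy-4,10-dimethyl-8-oxo-Δ1(6)-octalin-7-yl]acetate, via potassium dienolate 12 (not isolated)
Conditions: KOtBu (1.0 equiv), THF/t-BuOH, −20 °C; then 11, −78 to 0 °C; AcOH quench
Reagents that add atoms: none
Why: Deconjugative α-alkylation of an enone through its extended enolate. The γ-proton can be removed only at C1, because C5 is an epoxide carbon, and the enolate reacts at its α-carbon C7, which moves the double bond to the ring fusion C1=C6. The electrophile is expected to enter anti to the epoxide oxygen that overhangs the neighbouring position (7S); this centre is lost later.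

Step 8
Reactants: 13 methyl 2-[(4R,5S,7S,10R)-4,5-epoxy-4,10-dimethyl-8-oxo-Δ1(6)-octalin-7-yl]acetate
Product: 14 methyl 2-[(4R,5S,7S,8S,10R)-4,5-epoxy-8-hydroxy-4,10-dimethyl-Δ1(6)-octalin-7-yl]acetate
Conditions: (R)-2-methyl-CBS-oxazaborolidine (0.5 equiv), catecholborane, toluene/CH2Cl2, −78 °C; then pH 7 buffer
Reagents that add atoms: none
Why: Corey–Bakshi–Shibata reduction: the oxazaborolidine binds the ketone away from its larger flank (C7) and delivers hydride to one face. The (R)-catalyst is expected to give the 8S alcohol, cis to the C10 methyl, which is also the axial trajectory on the half-chair with pseudo-equatorial C7 and C10 groups. Catecholborane leaves the ester and epoxide alone.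

Step 9
Reactants: 14 methyl 2-[(4R,5S,7S,8S,10R)-4,5-epoxy-8-hydroxy-4,10-dimethyl-Δ1(6)-octalin-7-yl]acetate
Product: 15 methyl 2-[(4R,5S,7S,8S,10R)-4,5-epoxy-4,10-dimethyl-8-(triethylsilyloxy)-Δ1(6)-octalin-7-yl]acetate
Conditions: Et3SiCl, imidazole, 4-(dimethylamino)pyridine (cat.), CH2Cl2, 0 °C
Reagents that add atoms: chlorotriethylsilane, CC[Si](Cl)(CC)CC
Why: Silylation of the secondary alcohol before it can lactonise onto C12. The triethylsilyl ether survives steps 10–16 and can later be removed in the presence of the C1 tert-butyldimethylsilyl ether.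

Step 10
Reactants: 15 methyl 2-[(4R,5S,7S,8S,10R)-4,5-epoxy-4,10-dimethyl-8-(triethylsilyloxy)-Δ1(6)-octalin-7-yl]acetate
Product: 17 methyl 2-[(4R,5R,7R,8S,10R)-4,5-epoxy-4,10-dimethyl-1,6-dioxo-8-(triethylsilyloxy)cyclodecan-7-yl]acetate, via methoxy hydroperoxide 16 (not isolated)
Conditions: O3, CH2Cl2/MeOH 5:1, NaHCO3, Solvent Red 23 (indicator), −78 °C; then Me2S, −78 to 0 °C; used at once
Reagents that add atoms: ozone, [O-][O+]=O
Why: Ozone adds as a 1,3-dipole to the only C=C bond, the electron-rich tetrasubstituted C1=C6 alkene, and the primary ozonide fragments to the C6 ketone and a carbonyl oxide at C1, the inductively withdrawing epoxide disfavouring the carbonyl oxide at C6. Methanol traps the carbonyl oxide as the methoxy hydroperoxide 16, which Me2S reduces to the C1 ketone. The closest known reaction type is ozonolytic cleavage of the ring-fusion double bond of 9,10-octalins to cyclodecane-1,6-diones. No ring is closed by bond formation: cutting the bond shared by rings A and B merges them into the ten-membered ring, so there is no cyclisation mode, no entropic penalty and no need for high dilution. No stereocentre is created; C1 and C6 become trigonal, and C4, C5, C7, C8 and C10 are carried over unchanged (the descriptors of C5 and C7 change only because a neighbour gains priority). The selectivity needed is chemoselectivity: cleavage of the alkene without opening the allylic epoxide, over-oxidation, or loss of the silyl ether and ester. It is secured by the absence of any other π-bond, by the high rate of ozone addition to a tetraalkyl alkene at −78 °C with an indicator dye marking the end point, and by solid NaHCO3 keeping the methanolic medium neutral. The diketone is not purified, because acid, base or silica could trigger transannular aldol reaction or β-elimination of the C8 silyloxy group.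

Step 11
Reactants: 17 methyl 2-[(4R,5R,7R,8S,10R)-4,5-epoxy-4,10-dimethyl-1,6-dioxo-8-(triethylsilyloxy)cyclodecan-7-yl]acetate
Product: 19 (1S,4R,5S,6S,7S,8S,10R)-4,5-epoxy-1-hydroxy-8-(triethylsilyloxy)-13-norgermacran-12,6-olide, via diol ester 18 (not isolated)
Conditions: Zn(BH4)2, Et2O, −40 to 0 °C; then 25 °C; aq. NH4Cl
Reagents that add atoms: none
Why: Zn(BH4)2 reduces both ketones. At C6, zinc is expected to chelate the carbonyl and epoxide oxygens so that hydride enters opposite C4, giving the anti epoxy alcohol (6S). At C1, a Felkin–Anh approach anti to C9 and past H10 gives 1S, cis to the C10 methyl. The C6 zinc alkoxide then attacks the C12 ester (5-exo-trig) and expels methoxide, so the trans-fused γ-lactone forms in the same flask.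

Step 12
Reactants: 19 (1S,4R,5S,6S,7S,8S,10R)-4,5-epoxy-1-hydroxy-8-(triethylsilyloxy)-13-norgermacran-12,6-olide
Product: 20 (1S,4R,5S,6S,7S,8S,10R)-1-(tert-butyldimethylsilyloxy)-4,5-epoxy-8-(triethylsilyloxy)-13-norgermacran-12,6-olide
Conditions: t-BuMe2SiOTf, 2,6-lutidine, CH2Cl2, −78 °C
Reagents that add atoms: tert-butyldimethylsilyl trifluoromethanesulfonate, CC(C)(C)[Si](C)(C)OS(=O)(=O)C(F)(F)F
Why: Silylation of the only free hydroxyl under cold, buffered conditions. It blocks transannular attack of O1 on the epoxide and removes the acidic proton before the enolate steps.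

Step 13
Reactants: 20 (1S,4R,5S,6S,7S,8S,10R)-1-(tert-butyldimethylsilyloxy)-4,5-epoxy-8-(triethylsilyloxy)-13-norgermacran-12,6-olide
Product: 22 (1S,4R,5S,6S,7S,8S,10R,11R)-1-(tert-butyldimethylsilyloxy)-4,5-epoxy-13-hydroxy-8-(triethylsilyloxy)germacran-12,6-olide, via lithium enolate 21 (not isolated)
Conditions: LiN(iPr)2, THF, −78 °C; then CH2O (gas, from paraformaldehyde), −78 to −40 °C; aq. NH4Cl
Reagents that add atoms: formaldehyde, C=O
Why: Aldol reaction of the lactone enolate with monomeric formaldehyde. C11 is the only acidic position, and the electrophile enters anti to C8, on the face of H7.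

Step 14
Reactants: 22 (1S,4R,5S,6S,7S,8S,10R,11R)-1-(tert-butyldimethylsilyloxy)-4,5-epoxy-13-hydroxy-8-(triethylsilyloxy)germacran-12,6-olide
Product: 24 (1S,4R,5S,6S,7S,8S,10R,11R)-1-(tert-butyldimethylsilyloxy)-4,5-epoxy-13-hydroxy-11-(phenylselanyl)-8-(triethylsilyloxy)germacran-12,6-olide, via dilithium alkoxide enolate 23 (not isolated)
Conditions: LiN(iPr)2 (2.3 equiv), THF, −78 to −40 °C; then PhSeCl, −78 °C
Reagents that add atoms: benzeneselenenyl chloride, Cl[Se]c1ccccc1
Why: Two equivalents of base give the alkoxide enolate (a β-oxido ester enolate does not eliminate). Selenenylation at C11 again occurs on the face of H7, so selenium ends up cis to H7, as the syn-elimination requires.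

Step 15
Reactants: 24 (1S,4R,5S,6S,7S,8S,10R,11R)-1-(tert-butyldimethylsilyloxy)-4,5-epoxy-13-hydroxy-11-(phenylselanyl)-8-(triethylsilyloxy)germacran-12,6-olide
Product: 26 (1S,4R,5S,6S,8S,10R)-1-(tert-butyldimethylsilyloxy)-4,5-epoxy-13-hydroxy-8-(triethylsilyloxy)germacr-7(11)-en-12,6-olide, via selenoxide 25 (not isolated)
Conditions: 30% H2O2, pyridine, CH2Cl2, 0 to 25 °C
Reagents that add atoms: none
Why: Oxidation to the selenoxide and spontaneous syn-elimination. With H7 cis to selenium the double bond forms in the ring (C7=C11); elimination toward the carbinol carbon C13 is the disfavoured direction. Pyridine buffers the selenenic acid and protects the epoxide.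

Step 16
Reactants: 26 (1S,4R,5S,6S,8S,10R)-1-(tert-butyldimethylsilyloxy)-4,5-epoxy-13-hydroxy-8-(triethylsilyloxy)germacr-7(11)-en-12,6-olide
Product: 27 (1S,4R,5S,6S,8S,10R)-13-acetoxy-1-(tert-butyldimethylsilyloxy)-4,5-epoxy-8-(triethylsilyloxy)germacr-7(11)-en-12,6-olide
Conditions: Ac2O, pyridine, 4-(dimethylamino)pyridine (cat.), CH2Cl2, 0 °C
Reagents that add atoms: acetic anhydride, CC(=O)OC(C)=O
Why: Nucleophile-catalysed acetylation of the only free, primary allylic hydroxyl.

Step 17
Reactants: 27 (1S,4R,5S,6S,8S,10R)-13-acetoxy-1-(tert-butyldimethylsilyloxy)-4,5-epoxy-8-(triethylsilyloxy)germacr-7(11)-en-12,6-olide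
Product: 28 (1S,4R,5S,6S,8S,10R)-13-acetoxy-1-(tert-butyldimethylsilyloxy)-4,5-epoxy-8-hydroxygermacr-7(11)-en-12,6-olide
Conditions: HF·pyridine, excess pyridine, THF, 0 °C
Reagents that add atoms: none
Why: Buffered fluoride cleavage: a secondary triethylsilyl ether is cleaved far faster than a secondary tert-butyldimethylsilyl ether. Excess pyridine keeps the medium near neutral for the epoxide, allylic acetate and butenolide.

Step 18
Reactants: 28 (1S,4R,5S,6S,8S,10R)-13-acetoxy-1-(tert-butyldimethylsilyloxy)-4,5-epoxy-8-hydroxygermacr-7(11)-en-12,6-olide; 29 (E)-2-methylbut-2-enoyl chloride (tigloyl chloride)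
Product: 30 (1S,4R,5S,6S,8S,10R)-13-acetoxy-1-(tert-butyldimethylsilyloxy)-4,5-epoxy-8-[(E)-2-methylbut-2-enoyloxy]germacr-7(11)-en-12,6-olide
Conditions: pyridine, 4-(dimethylamino)pyridine (cat.), CH2Cl2, 0 to 25 °C
Reagents that add atoms: none
Why: Acylation of the C8 alcohol by the acid chloride through the acylpyridinium ion. The E-configured tigloyl group is the stable isomer and is not scrambled. Mild base and low temperature limit lactone migration from O6 to O8 and acetyl migration.

Step 19
Reactants: 30 (1S,4R,5S,6S,8S,10R)-13-acetoxy-1-(tert-butyldimethylsilyloxy)-4,5-epoxy-8-[(E)-2-methylbut-2-enoyloxy]germacr-7(11)-en-12,6-olide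
Product: 31 (1S,4R,5S,6S,8S,10R)-13-acetoxy-4,5-epoxy-1-hydroxy-8-[(E)-2-methylbut-2-enoyloxy]germacr-7(11)-en-12,6-olide (CNP0159184.1)
Conditions: HF·pyridine, pyridine, THF, 0 to 25 °C
Reagents that add atoms: none
Why: Fluoride-mediated cleavage of the remaining silyl ether under pyridine buffering releases the C1 alcohol without touching the esters. Work-up is kept neutral to avoid transannular opening of the epoxide.

## Compound list

1 | (2-methoxy-4-methylphenyl)boronic acid | COc1cc(C)ccc1B(O)O | starting material
2 | (E)-pent-3-en-2-one | C/C=C/C(C)=O | starting material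
3 | (4R)-4-(2-methoxy-4-methylphenyl)pentan-2-one | CC(=O)C[C@@H](C)c1ccc(C)cc1OC | intermediate
4 | 2-[(2R)-2-(2-methoxy-4-methylphenyl)propyl]-2-methyl-1,3-dioxolane | CC1(C[C@@H](C)c2ccc(C)cc2OC)OCCO1 | intermediate
5 | 2-[(2R)-2-(2-methoxy-4-methylcyclohexa-1,4-dien-1-yl)propyl]-2-methyl-1,3-dioxolane | COC1=C([C@H](C)CC2(C)OCCO2)CC=C(C)C1 | intermediate
6 | 3-methyl-6-[(2R)-4-oxopentan-2-yl]cyclohex-3-en-1-one, both epimers at the ring carbon bearing the side chain (C1 of the target); not isolated | CC(=O)C[C@@H](C)C1CC=C(C)CC1=O | intermediate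
7 | 3-methyl-6-[(2R)-4-oxopentan-2-yl]cyclohex-2-en-1-one, both epimers at C1 of the target | CC(=O)C[C@@H](C)C1CCC(C)=CC1=O | intermediate
8 | (4R)-8a-hydroxy-4,7-dimethyl-3,4,4a,5,6,8a-hexahydronaphthalen-2(1H)-one (ketol; ring-fusion centres not defined; not isolated) | C[C@@H]1CC(=O)CC2(O)C=C(C)CCC12 | intermediate
9 | (4R)-4,7-dimethyl-4,4a,5,6-tetrahydronaphthalen-2(3H)-one (target locants: 8-ketone, C6=C7 and C4=C5, 10R; C1 epimers) | C[C@@H]1CC(=O)C=C2C=C(C)CCC12 | intermediate
10 | (4R,7R,8S)-7,8-epoxy-4,7-dimethyl-4,4a,5,6,7,8-hexahydronaphthalen-2(3H)-one (target locants: 4R,5S-epoxide, 10R, 8-ketone, C6=C7; C1 epimers) | C[C@@H]1CC(=O)C=C2[C@@H]3O[C@]3(C)CCC12 | intermediate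
11 | methyl bromoacetate | COC(=O)CBr | starting material
12 | potassium dienolate of 10 (O–C8=C7–C6=C1; not isolated) | C[C@@H]1CC([O-])=CC2=C1CC[C@@]1(C)O[C@H]12.[K+] | intermediate
13 | methyl 2-[(4R,5S,7S,10R)-4,5-epoxy-4,10-dimethyl-8-oxo-Δ1(6)-octalin-7-yl]acetate | O=C1C[C@@H](C)C2=C([C@@H]3O[C@]3(C)CC2)[C@@H]1CC(=O)OC | intermediate
14 | methyl 2-[(4R,5S,7S,8S,10R)-4,5-epoxy-8-hydroxy-4,10-dimethyl-Δ1(6)-octalin-7-yl]acetate | O[C@H]1C[C@@H](C)C2=C([C@@H]3O[C@]3(C)CC2)[C@@H]1CC(=O)OC | intermediate
15 | methyl 2-[(4R,5S,7S,8S,10R)-4,5-epoxy-4,10-dimethyl-8-(triethylsilyloxy)-Δ1(6)-octalin-7-yl]acetate (key-step precursor) | CC[Si](CC)(CC)O[C@H]1C[C@@H](C)C2=C([C@@H]3O[C@]3(C)CC2)[C@@H]1CC(=O)OC | intermediate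
16 | methyl 2-[(4R,5R,7R,8S,10R)-4,5-epoxy-1-hydroperoxy-1-methoxy-4,10-dimethyl-6-oxo-8-(triethylsilyloxy)cyclodecan-7-yl]acetate (C1 not defined; not isolated) | CC[Si](CC)(CC)O[C@H]1C[C@@H](C)C(OC)(OO)CC[C@@]2(C)O[C@H]2C(=O)[C@@H]1CC(=O)OC | intermediate
17 | methyl 2-[(4R,5R,7R,8S,10R)-4,5-epoxy-4,10-dimethyl-1,6-dioxo-8-(triethylsilyloxy)cyclodecan-7-yl]acetate (key-step product) | CC[Si](CC)(CC)O[C@H]1C[C@@H](C)C(=O)CC[C@@]2(C)O[C@H]2C(=O)[C@@H]1CC(=O)OC | intermediate
18 | methyl 2-[(1S,4R,5S,6S,7S,8S,10R)-4,5-epoxy-1,6-dihydroxy-4,10-dimethyl-8-(triethylsilyloxy)cyclodecan-7-yl]acetate (not isolated) | CC[Si](CC)(CC)O[C@H]1C[C@@H](C)[C@@H](O)CC[C@@]2(C)O[C@H]2[C@@H](O)[C@@H]1CC(=O)OC | intermediate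
19 | (1S,4R,5S,6S,7S,8S,10R)-4,5-epoxy-1-hydroxy-8-(triethylsilyloxy)-13-norgermacran-12,6-olide (trans-fused γ-lactone) | CC[Si](CC)(CC)O[C@H]1C[C@@H](C)[C@@H](O)CC[C@@]2(C)O[C@H]2[C@H]2OC(=O)C[C@H]12 | intermediate
20 | (1S,4R,5S,6S,7S,8S,10R)-1-(tert-butyldimethylsilyloxy)-4,5-epoxy-8-(triethylsilyloxy)-13-norgermacran-12,6-olide | CC[Si](CC)(CC)O[C@H]1C[C@@H](C)[C@@H](O[Si](C)(C)C(C)(C)C)CC[C@@]2(C)O[C@H]2[C@H]2OC(=O)C[C@H]12 | intermediate
21 | lithium enolate of 20 (C11=C12–OLi; not isolated) | CC[Si](CC)(CC)O[C@H]1C[C@@H](C)[C@@H](O[Si](C)(C)C(C)(C)C)CC[C@@]2(C)O[C@H]2[C@H]2OC([O-])=C[C@H]12.[Li+] | intermediate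
22 | (1S,4R,5S,6S,7S,8S,10R,11R)-1-(tert-butyldimethylsilyloxy)-4,5-epoxy-13-hydroxy-8-(triethylsilyloxy)germacran-12,6-olide (CH2OH cis to H7) | CC[Si](CC)(CC)O[C@H]1C[C@@H](C)[C@@H](O[Si](C)(C)C(C)(C)C)CC[C@@]2(C)O[C@H]2[C@H]2OC(=O)[C@@H](CO)[C@H]12 | intermediate
23 | dilithium alkoxide enolate of 22 (not isolated) | CC[Si](CC)(CC)O[C@H]1C[C@@H](C)[C@@H](O[Si](C)(C)C(C)(C)C)CC[C@@]2(C)O[C@H]2[C@H]2OC([O-])=C(C[O-])[C@H]12.[Li+].[Li+] | intermediate
24 | (1S,4R,5S,6S,7S,8S,10R,11R)-1-(tert-butyldimethylsilyloxy)-4,5-epoxy-13-hydroxy-11-(phenylselanyl)-8-(triethylsilyloxy)germacran-12,6-olide (Se cis to H7) | CC[Si](CC)(CC)O[C@H]1C[C@@H](C)[C@@H](O[Si](C)(C)C(C)(C)C)CC[C@@]2(C)O[C@H]2[C@H]2OC(=O)[C@@](CO)([Se]c3ccccc3)[C@H]12 | intermediate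
25 | selenoxide of 24 (Se configuration not defined; not isolated) | CC[Si](CC)(CC)O[C@H]1C[C@@H](C)[C@@H](O[Si](C)(C)C(C)(C)C)CC[C@@]2(C)O[C@H]2[C@H]2OC(=O)[C@@](CO)([Se](=O)c3ccccc3)[C@H]12 | intermediate
26 | (1S,4R,5S,6S,8S,10R)-1-(tert-butyldimethylsilyloxy)-4,5-epoxy-13-hydroxy-8-(triethylsilyloxy)germacr-7(11)-en-12,6-olide | CC[Si](CC)(CC)O[C@H]1C[C@@H](C)[C@@H](O[Si](C)(C)C(C)(C)C)CC[C@@]2(C)O[C@H]2[C@H]2OC(=O)C(CO)=C12 | intermediate
27 | (1S,4R,5S,6S,8S,10R)-13-acetoxy-1-(tert-butyldimethylsilyloxy)-4,5-epoxy-8-(triethylsilyloxy)germacr-7(11)-en-12,6-olide | CC[Si](CC)(CC)O[C@H]1C[C@@H](C)[C@@H](O[Si](C)(C)C(C)(C)C)CC[C@@]2(C)O[C@H]2[C@H]2OC(=O)C(COC(C)=O)=C12 | intermediate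
28 | (1S,4R,5S,6S,8S,10R)-13-acetoxy-1-(tert-butyldimethylsilyloxy)-4,5-epoxy-8-hydroxygermacr-7(11)-en-12,6-olide | O[C@H]1C[C@@H](C)[C@@H](O[Si](C)(C)C(C)(C)C)CC[C@@]2(C)O[C@H]2[C@H]2OC(=O)C(COC(C)=O)=C12 | intermediate
29 | (E)-2-methylbut-2-enoyl chloride (tigloyl chloride) | C/C=C(\C)C(=O)Cl | starting material
30 | (1S,4R,5S,6S,8S,10R)-13-acetoxy-1-(tert-butyldimethylsilyloxy)-4,5-epoxy-8-[(E)-2-methylbut-2-enoyloxy]germacr-7(11)-en-12,6-olide | C/C=C(\C)C(=O)O[C@H]1C[C@@H](C)[C@@H](O[Si](C)(C)C(C)(C)C)CC[C@@]2(C)O[C@H]2[C@H]2OC(=O)C(COC(C)=O)=C12 | intermediate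
31 | (1S,4R,5S,6S,8S,10R)-13-acetoxy-4,5-epoxy-1-hydroxy-8-[(E)-2-methylbut-2-enoyloxy]germacr-7(11)-en-12,6-olide (CNP0159184.1) | C/C=C(\C)C(=O)O[C@H]1C[C@@H](C)[C@@H](O)CC[C@@]2(C)O[C@H]2[C@H]2OC(=O)C(COC(C)=O)=C12 | target

## Step count and least certain steps

Total step count: 19. Longest linear sequence: 19 steps, from 1 and 2 to 31; 11 and 29 enter in steps 7 and 18.

**Step 10 (key step).** The cleavage itself is unlikely to fail. The likely loss is further reaction of the product: transannular aldol reaction between an enolisable position (C2, C7) and the opposite carbonyl, β-elimination of the C8 silyloxy group from the C6 ketone, or abnormal fragmentation of the carbonyl oxide next to the epoxide. Fallback: the alkene is cleaved in two non-peroxidic steps. From 15, dihydroxylation with catalytic OsO4 and N-methylmorpholine N-oxide in the presence of pyridine gives the cis-1,6-diol F1. Glycol cleavage with Pb(OAc)4 in benzene over K2CO3 at 0 °C then gives the diketone, and the route is rejoined at 17.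

**Step 6.** The risk is poor facial selectivity, since the spiro model is being applied to a cyclic alkene inside a dienone. Sluggish oxygen transfer is also possible, because the C4=C5 bond is less electron-rich than an isolated trisubstituted alkene. Fallback: the epoxide is introduced one stage earlier, by nucleophilic instead of electrophilic epoxidation. From 7, H2O2 with a cinchona-derived primary amine salt (9-amino-9-deoxy-epi-quinine or its pseudo-enantiomer, iminium activation) epoxidises the ring enone to the epoxy diketone F2. Its aldol condensation (KOH, MeOH, 0 °C) closes ring B and returns to 10.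

**Step 7.** The risk is alkylation at the wrong site or more than once: kinetic deprotonation at C9, O-alkylation, a second alkylation at C7, or isomerisation of the product back into conjugation under residual base. Fallback: a neutral Stork enamine alkylation. From 10, pyrrolidine (benzene, reflux, removal of water) gives the dienamine F3, which can only be the N–C8=C7–C6=C1 isomer. Alkylation with 11 in MeCN and hydrolysis in aqueous NaOAc/AcOH buffer give 13.

**Step 8.** The risk is poor facial selectivity. If the half-chair with pseudo-axial C7 and C10 groups dominates, the ring's own bias opposes the catalyst and favours the 8R alcohol. Fallback: the centre is inverted, not reduced again. From 13, reduction with NaBH4/CeCl3·7H2O in MeOH at −78 °C gives the 8R alcohol F4, which is kept cold to prevent lactonisation. Mitsunobu reaction (PPh3, diisopropyl azodicarboxylate, 4-nitrobenzoic acid) gives the inverted 8S 4-nitrobenzoate F5. K2CO3 in MeOH at 0 °C cleaves the aryl ester and returns to 14.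

**Step 11.** The risk is poor or wrong facial selectivity, most of all at C1. The conformation of the ten-membered diketone, not the acyclic chelation and Felkin–Anh models, decides which carbonyl face is exposed. Payne rearrangement of the C6 alkoxide before lactonisation is a second risk. Fallback: the two carbonyls are reduced one after the other, each with its own reagent. From 17, NaBH4/CeCl3·7H2O in MeOH at −78 °C reduces the more electrophilic α-epoxy ketone at C6, and lactonisation gives the keto lactone F6, which no longer has a transannular partner. The C1 ketone is then reduced under catalyst control (CBS-oxazaborolidine, catecholborane), which returns to 19.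

**Step 14.** The risks are retro-aldol loss of formaldehyde from the alkoxide, incomplete formation of the tetrasubstituted enolate, or selenium entering trans to H7 so that elimination into the ring is impossible. Fallback: C13 is introduced at the aldehyde oxidation level, so that no dianion is needed. From 20, LiN(iPr)2 and ethyl formate give the α-formyl lactone F7 (enolised). PhSeCl with pyridine in CH2Cl2 selenenylates it at C11 to the formyl selenide F8. H2O2 gives the formyl butenolide F9 by selenoxide elimination, and Luche reduction (NaBH4, CeCl3·7H2O, MeOH, −78 °C) of the aldehyde returns to 26.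

## Further compounds

F1 | step 10 | methyl 2-[(4R,5S,7R,8S,10R)-4,5-epoxy-1,6-dihydroxy-4,10-dimethyl-8-(triethylsilyloxy)decalin-7-yl]acetate (cis-1,6-diol, face not defined) | CC[Si](CC)(CC)O[C@H]1C[C@@H](C)C2(O)CC[C@@]3(C)O[C@H]3C2(O)[C@@H]1CC(=O)OC
F2 | step 6 | (2R,3R)-2,3-epoxy-3-methyl-6-[(2R)-4-oxopentan-2-yl]cyclohexan-1-one (target locants 5R,4R; C1 epimers) | CC(=O)C[C@@H](C)C1CC[C@@]2(C)O[C@H]2C1=O
F3 | step 7 | pyrrolidine dienamine of 10 (N–C8=C7–C6=C1; 4R,5S,10R) | C[C@@H]1CC(N2CCCC2)=CC2=C1CC[C@@]1(C)O[C@H]12
F4 | step 8 | methyl 2-[(4R,5S,7S,8R,10R)-4,5-epoxy-8-hydroxy-4,10-dimethyl-Δ1(6)-octalin-7-yl]acetate (8-epimer of 14) | O[C@@H]1C[C@@H](C)C2=C([C@@H]3O[C@]3(C)CC2)[C@@H]1CC(=O)OC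
F5 | step 8 | methyl 2-[(4R,5S,7S,8S,10R)-4,5-epoxy-4,10-dimethyl-8-(4-nitrobenzoyloxy)-Δ1(6)-octalin-7-yl]acetate | O=C(O[C@H]1C[C@@H](C)C2=C([C@@H]3O[C@]3(C)CC2)[C@@H]1CC(=O)OC)c1ccc(cc1)[N+](=O)[O-]
F6 | step 11 | (4R,5S,6S,7S,8S,10R)-4,5-epoxy-1-oxo-8-(triethylsilyloxy)-13-norgermacran-12,6-olide | CC[Si](CC)(CC)O[C@H]1C[C@@H](C)C(=O)CC[C@@]2(C)O[C@H]2[C@H]2OC(=O)C[C@H]12
F7 | step 14 | (1S,4R,5S,6S,7S,8S,10R)-1-(tert-butyldimethylsilyloxy)-4,5-epoxy-13-oxo-8-(triethylsilyloxy)germacran-12,6-olide (α-formyl lactone, enolised, C11 not defined) | CC[Si](CC)(CC)O[C@H]1C[C@@H](C)[C@@H](O[Si](C)(C)C(C)(C)C)CC[C@@]2(C)O[C@H]2[C@H]2OC(=O)C(C=O)[C@H]12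
F8 | step 14 | (1S,4R,5S,6S,7S,8S,10R)-1-(tert-butyldimethylsilyloxy)-4,5-epoxy-13-oxo-11-(phenylselanyl)-8-(triethylsilyloxy)germacran-12,6-olide (Se cis to H7) | CC[Si](CC)(CC)O[C@H]1C[C@@H](C)[C@@H](O[Si](C)(C)C(C)(C)C)CC[C@@]2(C)O[C@H]2[C@H]2OC(=O)[C@@](C=O)([Se]c3ccccc3)[C@H]12
F9 | step 14 | (1S,4R,5S,6S,8S,10R)-1-(tert-butyldimethylsilyloxy)-4,5-epoxy-13-oxo-8-(triethylsilyloxy)germacr-7(11)-en-12,6-olide | CC[Si](CC)(CC)O[C@H]1C[C@@H](C)[C@@H](O[Si](C)(C)C(C)(C)C)CC[C@@]2(C)O[C@H]2[C@H]2OC(=O)C(C=O)=C12
A1 | alternative 1 | 4,5-deoxy (Z-alkene) lactone with tiglate and acetate, C1 triethylsilyl ether | C/C=C(\C)C(=O)O[C@H]1C[C@@H](C)[C@@H](O[Si](CC)(CC)CC)CC/C(C)=C\[C@H]2OC(=O)C(COC(C)=O)=C12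
A2 | alternative 1 | open-chain (Z)-alkenyl iodide with C6 aldehyde and cis C12 methyl ester on the C7=C11 enoate | C/C=C(\C)C(=O)O[C@@H](C[C@@H](C)[C@@H](O[Si](CC)(CC)CC)CC/C(C)=C\I)/C(C=O)=C(\COC(C)=O)C(=O)OC
A3 | alternative 2 | cis,anti,cis photoadduct (silyloxy cyclohexanone fused to a dimethylbicyclo[2.2.0]hexane) | CC(C)(C)[Si](C)(C)O[C@H]1C[C@]2(C)[C@H]3CC[C@@]3(C)[C@@H]2C(=O)C1
A4 | alternative 2 | (5S)-5-(tert-butyldimethylsilyloxy)-3-methylcyclohex-2-en-1-one | CC(C)(C)[Si](C)(C)O[C@H]1CC(C)=CC(=O)C1
A5 | alternative 2 | 1-methylcyclobutene | CC1=CCC1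
A6 | alternative 3 | butenolide with C13 acetate (C4,C5 acetonide, C8 OPMB, C1 OTBS) | COc1ccc(CO[C@H]2C[C@@H](C)[C@@H](O[Si](C)(C)C(C)(C)C)CC[C@@]3(C)OC(C)(C)O[C@@H]3[C@H]3OC(=O)C(COC(C)=O)=C23)cc1
A7 | alternative 3 | ring dienoic acid: (E)-C6=C7 cyclodecene carrying the 2-propenoic acid unit (C11=C13, C12 acid) on C7 | COc1ccc(CO[C@H]2C[C@@H](C)[C@@H](O[Si](C)(C)C(C)(C)C)CC[C@@]3(C)OC(C)(C)O[C@@H]3/C=C/2C(=C)C(=O)O)cc1
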